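Follow the rate of Q, not its amount, through these flasks.

| flask | J | L | remark | time |
|---|---|---|---|---|
| winter | 0.50 M | 0.49 M | run made earlier |  |
| dusk | 0.50 M | 0.33 M | run made earlier |  |
| midnight | 0.50 M | 0.73 M | run made earlier |  |
| Saturday's | 0.50 M | 0.490 M (fed, over 4.0 min) | all else is in the flask from the start; the feed brings no volume worth counting | 6.0 min |
| Sunday's | 0.50 M (in portions, 2, over 4.0 min) | 0.490 M | first portion at the start, last at 4.0 min | 6.0 min |
| Wednesday's | 0.50 M (fed, over 4.0 min) | 0.490 M | all else is in the flask from the start; the feed brings no volume worth counting | 6.0 min |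
| Tuesday's | 0.50 M | 0.490 M | everything together at the start | 6.0 min |

- winter (time / min: Q / %, E / %): 0.250: 2.6, 51.4; 0.500: 4.2, 49.2; 0.833: 7.7, 46.8; 1.33: 9.4, 42.2; 2.00: 12.0, 38.8; 4.00: 17.4, 26.6
- dusk (time / min: Q / %, E / %): 0.500: 1.8, 38.2; 0.833: 1.7, 35.5; 1.33: 4.5, 33.5; 2.00: 6.1, 31.5; 4.00: 9.7, 23.3; 6.00: 10.9, 19.3
- midnight (time / min: Q / %, E / %): 0.417: 7.1, 61.7; 1.33: 17.9, 47.6; 2.00: 24.5, 40.0; 3.00: 27.5, 34.0; 5.00: 32.7, 24.2; 6.00: 35.1, 19.8

(standard deviation of a reading: 1 percentage point)

- the flask with the highest amount of Q, in percent of the J charged ("all alike" if they lie within 1.5 percentage points) (Saturday's / Sunday's / Wednesday's / Tuesday's / all alike)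
- final Q, as a percentage of the J charged, in Saturday's
- final Q, as a percentage of the J charged, in Sunday's
- final Q, as a percentage of the J charged, in Wednesday's
- final Q, as a percentage of the J charged, in Tuesday's

- steps under discussion: L + E -> Q; J + L <-> E; L -> X

**Rate rule.** L is the limiting reagent, charged at 0.490 M against 0.50 M of J, and its balance reads: free L, plus E, plus twice Q, plus X, equals the charge. In the winter run E already stands at 51.4 % after 0.250 min, so we hold J + L ⇌ E at equilibrium; L + E → Q then runs as cE squared over cJ. We call the factor in front the Q constant, and with amounts as fractions of the J charged the charge cancels. The last two winter readings give 0.133 min⁻¹. On the dusk run, with less L, it gives 0.0130 min⁻¹ where the readings show 0.0120 min⁻¹.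

**The slowing.** Tuesday's has the winter charges, so we start from the rate at the first winter reading, 0.0763 min⁻¹. By 4.00 min the fall of E has slowed it by a factor 3.73 and the rise of J by 1.22, leaving 0.0168 min⁻¹. The last winter interval slowed it by 2.42; we let the remaining 2.00 min slow it as much, average the two ends and add to 17.4 %, which gives 19.8 % for Tuesday's. We commit to 19.8 % for Tuesday's and reckon no figure for the dosed flasks.

**The forecast.** It names Tuesday's, with 20.2 % there, 16.4 % in Sunday's, 14.1 % in Saturday's and 13.6 % in Wednesday's: “Tuesday extends the winter run to about 20%.” Its Tuesday's figure stands above our 19.8 %.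

    L + E → Q (k = 0.0133 M⁻¹ s⁻¹)
    J + L ⇌ E (K = 5.83 M⁻¹, k = 0.627 M⁻¹ s⁻¹)
    L → X (k = 0.00322 s⁻¹)

**The result.** Tuesday's leads with 19.6 %, ahead of Sunday's 16.5 %, Saturday's 14.4 % and Wednesday's 13.2 %, and at 6.00 min Tuesday's holds 40.0 % of its L charge in Q against 26.5 % in X. Tuesday's final E and J put into the Q constant give a rate of 0.00980 min⁻¹. Tuesday's would lose first place to a Wednesday's with more L: with 1.2 M of L, that neighbour's final E and J give 0.0233 min⁻¹, and its Q reached 42.0 %.

Readings and results were generated by integration from invented constants; noise was put on by code.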